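**Plan**

- **Cuts.** Locants: C1 ring ketone, C2 isobutyryl carbon, C3 and C5 enol carbons, C4 monoprenyl carbon, C6 gem-diprenyl carbon. With the C3 hydroxyl masked as OEt, the retrosynthesis cuts C1–C2 and C3–C4 at once and ties C1 to C4 instead. This contracts the six-membered ring to 2,2,4-triprenylcyclobutane-1,3-dione and frees C2–C3 as the push–pull alkyne EtOC≡C–C(O)iPr.
- **Enabling feature.** The arc C4–C5(O)–C6–C1(O) is a 1,3-dicarbonyl unit with a nucleophilic end (C4) and an electrophilic end (C1), and C3/C2 of the alkyne carry the complementary polarity. Quaternary C6 cannot enolise, and a mirror plane through C4 and C6 makes the two carbonyls of the four-membered ring equivalent, so only one insertion product can form and ring strain pays for the C1–C4 cleavage.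
- **Further cuts.** The four-membered ring is cut by retro-[2+2] into bis(prenyl)ketene (diethyl malonate plus two prenyl bromide) and 1-ethoxy-5-methylhex-4-en-1-yne (ethoxyacetylene plus prenyl bromide). The ynone comes from ethoxyacetylene and the Weinreb amide of isobutyric acid.
- **Forward order.** Cyclobutenone ring by [2+2], hydrolysis to the dione, two-carbon ring expansion to the six-membered ring, removal of the ethyl group.
- **Stereochemistry.** The target is achiral: C6 carries two identical prenyl groups and no alkene has E/Z isomers, so nothing has to be set.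

Key step: step 9

Remark: 12, 17 and 18 are each drawn in one tautomeric form, and conjugate bases of numbered compounds made in the flask (malonate enolates, lithium ethoxyacetylide, the sodium enolate of 12) count as forms of the parent compound; 15 and 16 are written as anions without the sodium counter-ion.

**Step 1**
Reactants: 1 diethyl malonate; 2 prenyl bromide (1-bromo-3-methylbut-2-ene)
Product: 4 diethyl 2,2-bis(3-methylbut-2-enyl)malonate, via diethyl 2-(3-methylbut-2-enyl)malonate 3 (not isolated)
Conditions: NaH (2.2 equiv), THF–DMF, 0 °C; 2 (2.2 equiv), 0 °C → rt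
Reagents that add atoms: none
Why: Double malonic ester alkylation, in which the malonate enolate displaces the primary allylic bromide by SN2 and monoalkylated 3 is deprotonated again and alkylated a second time.

**Step 2**
Reactants: 4 diethyl 2,2-bis(3-methylbut-2-enyl)malonate
Product: 5 ethyl 5-methyl-2-(3-methylbut-2-enyl)hex-4-enoate
Conditions: LiCl, H2O, DMSO, 170 °C
Reagents that add atoms: none
Why: Krapcho dealkoxycarbonylation, in which chloride dealkylates one ester of the geminal diester and the carboxylate loses CO2 under neutral conditions that spare the acid-sensitive trisubstituted alkenes.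

**Step 3**
Reactants: 5 ethyl 5-methyl-2-(3-methylbut-2-enyl)hex-4-enoate
Product: 6 5-methyl-2-(3-methylbut-2-enyl)hex-4-enoic acid
Conditions: KOH, EtOH–H2O, reflux; then cold 1 M HCl to pH 3
Reagents that add atoms: potassium hydroxide, [K+].[OH-]
Why: Saponification of an α-branched ethyl ester, with cold acidification so that the free acid does not lactonise onto a prenyl alkene.

**Step 4**
Reactants: 6 5-methyl-2-(3-methylbut-2-enyl)hex-4-enoic acid
Product: 7 5-methyl-2-(3-methylbut-2-enyl)hex-4-enoyl chloride
Conditions: (COCl)2, cat. DMF, CH2Cl2, 0 °C → rt, used crude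
Reagents that add atoms: oxalyl chloride, ClC(=O)C(Cl)=O
Why: Vilsmeier-type activation of a carboxylic acid to its chloride, a conversion that prenylated acids routinely tolerate at or below room temperature.

**Step 5**
Reactants: 8 ethoxyacetylene; 2 prenyl bromide
Product: 9 1-ethoxy-5-methylhex-4-en-1-yne
Conditions: n-BuLi, THF, −78 °C; then 2, DMPU, −78 °C → rt
Reagents that add atoms: none
Why: Alkylation of a lithium alkoxyacetylide with a primary allylic bromide (SN2), helped by the dipolar cosolvent.

**Step 6**
Reactants: 7 5-methyl-2-(3-methylbut-2-enyl)hex-4-enoyl chloride; 9 1-ethoxy-5-methylhex-4-en-1-yne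
Product: 11 3-ethoxy-2,4,4-tris(3-methylbut-2-enyl)cyclobut-2-en-1-one, via bis(3-methylbut-2-enyl)ketene 10 (not isolated)
Conditions: Et3N, CH2Cl2, slow addition of 7, reflux (40 °C)
Reagents that add atoms: none
Why: Dehydrochlorination gives dialkylketene 10, which enters the classical ketene/1-alkoxyalkyne [2+2] cycloaddition; the nucleophilic alkyne carbon remote from OEt bonds to the ketene carbonyl carbon, which fixes the 3-ethoxy-2-prenyl pattern, and the one-carbon tether keeps the prenyl alkenes out of intramolecular cycloaddition.

**Step 7**
Reactants: 11 3-ethoxy-2,4,4-tris(3-methylbut-2-enyl)cyclobut-2-en-1-one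
Product: 12 3-hydroxy-2,4,4-tris(3-methylbut-2-enyl)cyclobut-2-en-1-one (enol form of 2,2,4-triprenylcyclobutane-1,3-dione)
Conditions: 1 M HCl, THF, rt
Reagents that add atoms: water, O
Why: Acid hydrolysis of a vinylogous ester, the standard unmasking of a 3-alkoxycyclobutenone to the strongly acidic cyclobutane-1,3-dione enol, dilute and cold enough to leave the prenyl groups alone.

**Step 8**
Reactants: 8 ethoxyacetylene; 13 N-methoxy-N-methylisobutyramide
Product: 14 1-ethoxy-4-methylpent-1-yn-3-one
Conditions: n-BuLi, THF, −78 °C; then 13, −78 → −20 °C; AcOH in THF, −78 °C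
Reagents that add atoms: none
Why: Weinreb ketone synthesis, in which the chelated tetrahedral adduct of the alkynyllithium prevents over-addition and the cold acetic acid quench limits addition of the released amine to the ynone.

**Step 9**
Reactants: 12 3-hydroxy-2,4,4-tris(3-methylbut-2-enyl)cyclobut-2-en-1-one; 14 1-ethoxy-4-methylpent-1-yn-3-one
Product: 17 3-ethoxy-5-hydroxy-4,6,6-tris(3-methylbut-2-enyl)-2-(2-methylpropanoyl)cyclohexa-2,4-dien-1-one (colupulone 3-O-ethyl ether), via allenolate adduct 15 (not isolated), via bicyclo[2.2.0]hexenolate 16 (not isolated)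
Conditions: NaH (1.05 equiv), THF, 0 °C; then 14, 0 °C → rt (kept below 40 °C); cold 1 M HCl to pH 3
Reagents that add atoms: none
Why: Proposed new method: the sodium enolate of 12, nucleophilic only at the prenyl-bearing ring carbon because the other α-carbon is quaternary, should add in Michael fashion to the ethoxy-bearing alkyne carbon of push–pull ynone 14 (new C3–C4 bond) to give allenolate 15, any O-alkenylation being reversible because the cyclobutenolate is an excellent leaving group from the resulting acylketene acetal. In the aprotic medium the allenolate carbon C2 should attack the flanking ring carbonyl C1 (4-exo-trig, new C1–C2 bond) to give cis-fused bicyclo[2.2.0]hexenolate 16, whose alkoxide expels the doubly stabilised C4 enolate by retro-aldol (Grob-type) cleavage of the central C1–C4 bond, so the six-membered ring arises by two-carbon ring expansion and not by a direct closure. The closest known reaction type is the base-mediated formal insertion of ynones, acetylenic esters and arynes into the C(O)–Cα σ-bond of cyclic 1,3-dicarbonyl compounds (Michael/aldol/retro-aldol ring expansion), which has not been shown for cyclobutane-1,3-diones or for alkoxy-ynones. The closure should cost no more strain than in the five- and six-ring precedents, since the strain of bicyclo[2.2.0]hexane is roughly twice that of cyclobutane, whereas the cleavage releases both small rings and ends in the delocalised anion of a β-triketone vinylogous ester. No stereocentre survives (the stereo-elements of 15 and 16 are transient and racemic), and regioselectivity is secured by the substrate, because the two carbonyls of 12 are mirror-related so that attack on either gives the same product, while the polarity of 14 places OEt on C3 and the isobutyryl group on C2. Chemoselectivity needs the low temperature, which keeps the cyclobutenone form of 12 from electrocyclic opening to a vinylketene that the prenyl alkenes would trap by intramolecular [2+2] cycloaddition.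

**Step 10**
Reactants: 17 colupulone 3-O-ethyl ether
Product: 18 colupulone, 3,5-dihydroxy-4,6,6-tris(3-methylbut-2-enyl)-2-(2-methylpropanoyl)cyclohexa-2,4-dien-1-one
Conditions: 1 M HCl, THF, rt → 40 °C, argon
Reagents that add atoms: water, O
Why: Acid hydrolysis of a vinylogous ester by addition–elimination of water at C3, which is activated by the C1 and isobutyryl carbonyls; dilute acid and exclusion of air should avoid chroman formation and autoxidation.

**Compound list**

| No. | Name | SMILES | Role |
|---|---|---|---|
| 1 | diethyl malonate | CCOC(=O)CC(=O)OCC | starting material |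
| 2 | prenyl bromide | CC(C)=CCBr | starting material |
| 3 | diethyl 2-(3-methylbut-2-enyl)malonate | CCOC(=O)C(CC=C(C)C)C(=O)OCC | intermediate |
| 4 | diethyl 2,2-bis(3-methylbut-2-enyl)malonate | CCOC(=O)C(CC=C(C)C)(CC=C(C)C)C(=O)OCC | intermediate |
| 5 | ethyl 5-methyl-2-(3-methylbut-2-enyl)hex-4-enoate | CCOC(=O)C(CC=C(C)C)CC=C(C)C | intermediate |
| 6 | 5-methyl-2-(3-methylbut-2-enyl)hex-4-enoic acid | OC(=O)C(CC=C(C)C)CC=C(C)C | intermediate |
| 7 | 5-methyl-2-(3-methylbut-2-enyl)hex-4-enoyl chloride | ClC(=O)C(CC=C(C)C)CC=C(C)C | intermediate |
| 8 | ethoxyacetylene | CCOC#C | starting material |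
| 9 | 1-ethoxy-5-methylhex-4-en-1-yne | CCOC#CCC=C(C)C | intermediate |
| 10 | bis(3-methylbut-2-enyl)ketene | O=C=C(CC=C(C)C)CC=C(C)C | intermediate |
| 11 | 3-ethoxy-2,4,4-tris(3-methylbut-2-enyl)cyclobut-2-en-1-one | CCOC1=C(CC=C(C)C)C(=O)C1(CC=C(C)C)CC=C(C)C | intermediate |
| 12 | 3-hydroxy-2,4,4-tris(3-methylbut-2-enyl)cyclobut-2-en-1-one | OC1=C(CC=C(C)C)C(=O)C1(CC=C(C)C)CC=C(C)C | intermediate |
| 13 | N-methoxy-N-methylisobutyramide | CC(C)C(=O)N(C)OC | starting material |
| 14 | 1-ethoxy-4-methylpent-1-yn-3-one | CCOC#CC(=O)C(C)C | intermediate |
| 15 | allenolate adduct (anion; racemic allene axis) | CCOC(=C=C([O-])C(C)C)C1(CC=C(C)C)C(=O)C(CC=C(C)C)(CC=C(C)C)C1=O | intermediate |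
| 16 | cis-fused bicyclo[2.2.0]hex-2-en-1-olate (anion; racemic, one enantiomer drawn) | [O-][C@@]12C(C(=O)C(C)C)=C(OCC)[C@]1(CC=C(C)C)C(=O)C2(CC=C(C)C)CC=C(C)C | intermediate |
| 17 | colupulone 3-O-ethyl ether | CCOC1=C(C(=O)C(C)C)C(=O)C(CC=C(C)C)(CC=C(C)C)C(O)=C1CC=C(C)C | intermediate |
| 18 | colupulone | CC(C)=CCC1=C(O)C(CC=C(C)C)(CC=C(C)C)C(=O)C(C(=O)C(C)C)=C1O | target |

Total step count: 10
Longest linear sequence: 8 (steps 1, 2, 3, 4, 6, 7, 9, 10)

**Steps most likely to fail**

**Step 9.**
- What may go wrong: the enolate may react at oxygen and stay there. The allenolate may revert or pick up a proton before it closes onto the ring carbonyl. The ynone may oligomerise under base.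
- Fallback: this uses known chemistry only, sets out from 2 and gives up the ring expansion for a dearomative construction. Friedel–Crafts acylation of phloroglucinol with isobutyryl chloride (AlCl3, CH2Cl2–MeNO2) gives phlorisobutyrophenone F1.
- Exhaustive C-prenylation of its phenolate with three equivalents of 2 (NaOMe, MeOH, 0 °C) runs through the 3-prenyl ketone F2 and the 3,5-diprenyl ketone F3. The third alkylation falls on an already prenylated ring carbon, breaks the aromaticity and comes back to the route at 18.

**Step 6.**
- What may go wrong: dehydrochlorination of the α-branched acid chloride may be slow. The cycloaddition between a fully substituted ketene terminus and an internal ynol ether may be sterically retarded. The ynol ether may be protonated by the ammonium salt.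
- Fallback: this sets out from 7 and 8 and changes the order of bond formation. Ketene 10 is trapped with the unhindered parent alkyne 8 to give 3-ethoxy-4,4-bis(3-methylbut-2-enyl)cyclobut-2-en-1-one F4. Acid hydrolysis gives 3-hydroxy-4,4-bis(3-methylbut-2-enyl)cyclobut-2-en-1-one F5.
- The third prenyl group is then placed on the free ring carbon by Tsuji–Trost alkylation with 2 (Pd(PPh3)4, K2CO3, THF), in which O-prenylation is reversible under zerovalent palladium. This comes back to the route at 12.

**Step 8.**
- What may go wrong: the released N,O-dimethylhydroxylamine may add to the push–pull alkyne when the tetrahedral adduct collapses. The ynol ether may also be hydrated during work-up.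
- Fallback: this sets out from 8 and replaces acyl substitution by addition and oxidation. Lithium ethoxyacetylide adds to isobutyraldehyde (THF, −78 °C) to give racemic 1-ethoxy-4-methylpent-1-yn-3-ol F6. Oxidation of the propargylic alcohol with MnO2 (CH2Cl2, rt) comes back to the route at 14.

**Further compounds**
F1 | step 9 | 2-methyl-1-(2,4,6-trihydroxyphenyl)propan-1-one (phlorisobutyrophenone) | CC(C)C(=O)c1c(O)cc(O)cc1O
F2 | step 9 | 2-methyl-1-[2,4,6-trihydroxy-3-(3-methylbut-2-enyl)phenyl]propan-1-one | CC(C)C(=O)c1c(O)cc(O)c(CC=C(C)C)c1O
F3 | step 9 | 2-methyl-1-[2,4,6-trihydroxy-3,5-bis(3-methylbut-2-enyl)phenyl]propan-1-one | CC(C)C(=O)c1c(O)c(CC=C(C)C)c(O)c(CC=C(C)C)c1O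
F4 | step 6 | 3-ethoxy-4,4-bis(3-methylbut-2-enyl)cyclobut-2-en-1-one | CCOC1=CC(=O)C1(CC=C(C)C)CC=C(C)C
F5 | step 6 | 3-hydroxy-4,4-bis(3-methylbut-2-enyl)cyclobut-2-en-1-one | OC1=CC(=O)C1(CC=C(C)C)CC=C(C)C
F6 | step 8 | 1-ethoxy-4-methylpent-1-yn-3-ol (racemic) | CCOC#CC(O)C(C)C
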